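A flat target curve tempts me to write down an equilibrium, but a flat curve can also mean that one charge has been spent, and the two need different arithmetic.

| flask | substrate | solid reagent | remark | time |
|---|---|---|---|---|
| gamma | 1.5 M | 0.53 M | run made earlier |  |
| eta | 1.5 M | 0.79 M | run made earlier |  |
| theta | 0.75 M | 1.05 M | run made earlier |  |
| flask | 1.5 M | 1.05 M |  | 1.5 h |

| run | time / min | target / % |
|---|---|---|
| gamma | 4.00 | 24 |
| gamma | 8.00 | 36 |
| gamma | 15.0 | 36 |
| gamma | 30.0 | 33 |
| gamma | 50.0 | 35 |
| eta | 5.00 | 32 |
| eta | 15.0 | 53 |
| eta | 25.0 | 51 |
| eta | 40.0 | 53 |
| eta | 50.0 | 53 |
| theta | 10.0 | 54 |
| theta | 20.0 | 77 |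
| theta | 30.0 | 90 |
| theta | 40.0 | 96 |
| theta | 50.0 | 95 |

(each reading ± 1.5 percentage points)

- which holds at 1.5 h: what has brought the reaction to rest, or that it has not come to rest (for what has run out or reacted, a solid counts together with what of it has only dissolved) (it is still moving / all of the substrate has reacted / the partner has run out first / forward and back rates have come level)
- target at 1.5 h, in percent of the substrate charged

- given per volume of solution although it is solid: solid reagent
- at the start none of the solid reagent is in solution
- the reaction counts as stopped when no species that holds the substrate changes by six tenths of a point or more over the second half of the time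

So I write the balance of the solid reagent, which gamma, eta and the flask charge in the smaller amount: what was charged equals what is still solid, plus what is dissolved as partner, plus what has reacted. If one partner makes one target, target stops at the charge of solid reagent, the limiting reagent here. For the flask that is 70.0% of the substrate charged, and this ratio, solid reagent charged over substrate charged, is my ceiling C.

Now I read the runs against C. In gamma C is 35.3% and the last reading is 35%. In eta C is 52.7% and the last reading is 53%. Each level therefore follows its charge, within a scatter of 1.5 percentage points. In theta C is 140%, so the substrate is the smaller charge, and target reads 96% at 40.0 min and 95% at 50.0 min, far past both earlier levels.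

Eta already reads 53% at 15.0 min and reads 53% at 50.0 min, whereas the flask has 90 min. I therefore commit to target at C, with 30.0% of the substrate left over when the solid reagent gives out.

The forecast says the partner has run out first, with target 69.5% in a range from 67% to 71%, on the ground that “the solid reagent is consumed 1:1”.

The flask gives target 68.6%, and the partner has run out first, with 0% of the charged partner left at 1.50 h.

    tight pair ⇌ loose pair (K = 0.920, k = 6.94 min⁻¹)
    substrate ⇌ tight pair (K = 0.00290, k = 0.0792 min⁻¹)
    partner + tight pair → target (k = 2980 L mol⁻¹ min⁻¹)
    partner + loose pair → isomer of the product (k = 9240 L mol⁻¹ min⁻¹)
    solid reagent ⇌ partner, rate k5*(cs5 - [partner]) while solid is left; crystals form when [partner] > cs5 (solubility = 1.30 M, k = 0.154 min⁻¹)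

The isomer of the product stands at 1.42% at that time, and together with the target it fills C, 70.0%. A neighbour is the same flask with 0.42 M of solid reagent, so its C is 28.0%. It ends with target 26.9% and isomer of the product 1.09%, and 71.6% of its substrate is left.

Readings and results were computed with made-up constants; scatter was added.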